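The cyclohexenone ring (C1 carbonyl, C2=C3, C4H2, C5 carbinol, C6H2) is cut into the enone triad C1–C3 and the unit C4–C5(OH)–C6. The key step exploits that the tertiary carbinol C5 with its two flanking ring methylenes is a 2-alkylepichlorohydrin in disguise. In one flask the symmetric 1,3-bis(methylsulfanyl)allyl anion, a β-acylvinyl 1,3-dianion equivalent made in situ from its methoxy precursor, opens the epoxide CH2 of (R)-2-(chloromethyl)-2-nonadecyloxirane (C1–C6 bond), the C5 alkoxide relays to a new epoxide, and after relithiation the other allyl terminus closes the ring at the second CH2 (C3–C4 bond). The order of alkylations transcribes the epoxide configuration into C5; mercury-assisted hydrolysis unveils the enone.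

Key step: step 6

Remark: the side chain has 19 carbons (nonadecyl) and the target is the (5S) enantiomer; the ring numbering of the paragraph above is used throughout.

Step 1
Reactants: 1 1-bromononadecane; 2 prop-2-yn-1-ol
Product: 5 2-methylidenehenicosan-1-ol, via nonadecylmagnesium bromide 3 (not isolated), via alkenylmagnesium adduct 4 (not isolated)
Conditions: 1, Mg, THF, 50 °C; then 2 (0.45 equiv), CuI (10 mol%), 0 °C to reflux; cold 1 M HCl
Reagents that add atoms: none
Why: CuI-catalysed carbomagnesiation of the magnesium propargyl alkoxide (anti addition, alkyl to the internal carbon, magnesium to the terminal carbon in a five-membered chelate) should give the 2-alkyl allylic alcohol on protonation, the first equivalent of 3 serving only to deprotonate the hydroxyl group.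

Step 2
Reactants: 5 2-methylidenehenicosan-1-ol
Product: 6 [(2S)-2-nonadecyloxiran-2-yl]methanol
Conditions: Ti(OiPr)4 (10 mol%), L-(+)-diisopropyl tartrate (12 mol%), t-BuOOH, 4 Å molecular sieves, CH2Cl2, −20 °C
Reagents that add atoms: tert-butyl hydroperoxide, CC(C)(C)OO
Why: Sharpless asymmetric epoxidation of a 2-substituted allylic alcohol, in which the L-(+)-tartrate ligand should deliver oxygen to the face that gives the (S)-epoxy alcohol (the same sense as (S)-glycidol from allyl alcohol), setting the only stereocentre of the route.

Step 3
Reactants: 6 [(2S)-2-nonadecyloxiran-2-yl]methanol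
Product: 7 (2R)-2-(chloromethyl)-2-nonadecyloxirane
Conditions: PPh3, CCl4, NaHCO3, 65 °C
Reagents that add atoms: carbon tetrachloride, ClC(Cl)(Cl)Cl
Why: Appel reaction at the primary carbinol through an alkoxyphosphonium salt, buffered so that the epoxide should survive; no bond to the quaternary stereocentre is touched, and the descriptor becomes R only because CH2Cl outranks the ring CH2.

Step 4
Reactants: 8 epichlorohydrin (racemic)
Product: 9 1,3-bis(methylsulfanyl)propan-2-ol
Conditions: NaSMe (2.1 equiv), MeOH–H2O, 0 °C to rt
Reagents that add atoms: sodium methanethiolate, C[S-].[Na+]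
Why: Thiolate opens the epoxide, the alkoxide re-closes with loss of chloride and a second thiolate opens the new epoxide (two SN2 thioetherifications), which should give the achiral symmetric bis-sulfide.

Step 5
Reactants: 9 1,3-bis(methylsulfanyl)propan-2-ol
Product: 10 2-methoxy-1,3-bis(methylsulfanyl)propane
Conditions: NaH, MeI (1.05 equiv), THF, 0 °C to rt
Reagents that add atoms: iodomethane, CI
Why: Williamson ether synthesis on the secondary alkoxide installs the methoxide leaving group needed for the elimination that opens step 6.

Step 6
Reactants: 10 2-methoxy-1,3-bis(methylsulfanyl)propane; 7 (2R)-2-(chloromethyl)-2-nonadecyloxirane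
Product: 17 (1S)-3,5-bis(methylsulfanyl)-1-nonadecylcyclohex-3-en-1-ol, via 1,3-bis(methylsulfanyl)prop-1-ene 11 (not isolated), via 1,3-bis(methylsulfanyl)allyllithium 12 (not isolated), via lithium chlorohydrin alkoxide 13 (not isolated), via relay epoxide 14 (not isolated), via lithiated relay epoxide 15 (not isolated), via lithium cyclohexenyl alkoxide 16 (not isolated)
Conditions: 10, LiN(iPr)2 (2.0 equiv), THF, −78 to 0 °C; then 7 (1.0 equiv), −78 °C to rt; then LiN(iPr)2 (1.0 equiv), −78 to −30 °C; AcOH, −78 °C
Reagents that add atoms: none
Why: Two equivalents of LiN(iPr)2 eliminate methoxide from 10 (E1cB type) and deprotonate the resulting propene 11 to the symmetric allyl anion 12, which opens the epoxide of 7 at its CH2 (first C–C bond, between the future carbonyl carbon and the CH2 next to it); alkoxide 13 then expels chloride to give relay epoxide 14, and the third equivalent of base lithiates the allylic C–H to the thio-stabilised allyl anion 15, whose unsubstituted terminus opens the new epoxide at its CH2 (second C–C bond, between the future enone β-carbon and the other CH2). The closest known reaction types are the one-pot double alkylation of sulfur-stabilised carbanions with epichlorohydrin and the sequential α,γ-dialkylation of the 1,3-bis(methylsulfanyl)allyl anion as a β-acylvinyl dianion equivalent. The cyclohexene should close by 6-endo-tet epoxide opening at the primary carbon, because the 5-exo and 3-exo alternatives require substitution at the fully substituted epoxide carbon and closure through the substituted allyl terminus would give a strained cyclobutane. No stereocentre of consequence is created (the sulfur-bearing sp3 carbon forms as a mixture and is lost in step 7): the C–O bond of the quaternary carbon is never broken, so the configuration of 7 is carried into 17, and the order of the two alkylations decides which CH2 ends next to the future carbonyl. The step needs epoxide opening before chloride displacement, which the hindered neopentyl-type chloride secures, and no proton exchange at the remaining allylic C–H of the product, which would make the two sulfur-bearing carbons equivalent and racemise the material; exactly one equivalent of base in the second lithiation, low temperature, the anionic alkoxide form of 16 and the cold AcOH quench should suppress this.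

Step 7
Reactants: 17 (1S)-3,5-bis(methylsulfanyl)-1-nonadecylcyclohex-3-en-1-ol
Product: 18 (5S)-5-hydroxy-5-nonadecylcyclohex-2-en-1-one (CNP0103007.1)
Conditions: HgCl2 (2.2 equiv), CaCO3, MeCN–H2O (4:1), rt
Reagents that add atoms: water, O
Why: Mercury-assisted hydrolysis turns the sp2 carbon of the vinyl sulfide into the ketone and the allylic methylsulfanyl group leaves as the mercury thiolate with the double bond moving into conjugation (the standard unmasking of the bis(methylsulfanyl)allyl synthon), while the CaCO3 buffer should keep the tertiary β-hydroxy ketone from dehydrating; the stereocentre is not involved.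

Compound list
1 | 1-bromononadecane | CCCCCCCCCCCCCCCCCCCBr | starting material
2 | prop-2-yn-1-ol (propargyl alcohol) | C#CCO | starting material
3 | nonadecylmagnesium bromide | CCCCCCCCCCCCCCCCCCC[Mg]Br | intermediate
4 | alkenylmagnesium adduct, bromomagnesium (Z)-3-(bromomagnesio)-2-nonadecylprop-2-en-1-olate | CCCCCCCCCCCCCCCCCCC/C(CO[Mg]Br)=C/[Mg]Br | intermediate
5 | 2-methylidenehenicosan-1-ol | CCCCCCCCCCCCCCCCCCCC(=C)CO | intermediate
6 | [(2S)-2-nonadecyloxiran-2-yl]methanol | CCCCCCCCCCCCCCCCCCC[C@]1(CO)CO1 | intermediate
7 | (2R)-2-(chloromethyl)-2-nonadecyloxirane | CCCCCCCCCCCCCCCCCCC[C@]1(CCl)CO1 | intermediate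
8 | epichlorohydrin (racemic 2-(chloromethyl)oxirane) | ClCC1CO1 | starting material
9 | 1,3-bis(methylsulfanyl)propan-2-ol | CSCC(O)CSC | intermediate
10 | 2-methoxy-1,3-bis(methylsulfanyl)propane | CSCC(OC)CSC | intermediate
11 | 1,3-bis(methylsulfanyl)prop-1-ene (E/Z mixture) | CSC=CCSC | intermediate
12 | 1,3-bis(methylsulfanyl)allyllithium | CSC=CC([Li])SC | intermediate
13 | lithium (2R)-1-chloro-4,6-bis(methylsulfanyl)-2-nonadecylhex-5-en-2-olate (mixture at C4, E/Z) | CCCCCCCCCCCCCCCCCCC[C@](O[Li])(CCl)CC(SC)C=CSC | intermediate
14 | (2R)-2-[2,4-bis(methylsulfanyl)but-3-en-1-yl]-2-nonadecyloxirane (relay epoxide; mixture at the side-chain carbon, E/Z) | CCCCCCCCCCCCCCCCCCC[C@@]1(CC(SC)C=CSC)CO1 | intermediate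
15 | lithiated relay epoxide, (2R)-2-[2-lithio-2,4-bis(methylsulfanyl)but-3-en-1-yl]-2-nonadecyloxirane (delocalised allyl anion) | CCCCCCCCCCCCCCCCCCC[C@@]1(CC([Li])(SC)C=CSC)CO1 | intermediate
16 | lithium (1S)-3,5-bis(methylsulfanyl)-1-nonadecylcyclohex-3-en-1-olate | CCCCCCCCCCCCCCCCCCC[C@]1(O[Li])CC(SC)C=C(SC)C1 | intermediate
17 | (1S)-3,5-bis(methylsulfanyl)-1-nonadecylcyclohex-3-en-1-ol (both C5 epimers) | CCCCCCCCCCCCCCCCCCC[C@]1(O)CC(SC)C=C(SC)C1 | intermediate
18 | (5S)-5-hydroxy-5-nonadecylcyclohex-2-en-1-one (CNP0103007.1) | CCCCCCCCCCCCCCCCCCC[C@]1(O)CC=CC(=O)C1 | target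

Total step count: 7.
Longest linear sequence: 5 steps (steps 1, 2, 3, 6, 7; the reagent branch 4, 5, 6, 7 has 4 steps).

Steps most likely to fail

1. Step 6. What may go wrong: proton transfer between the lithiated species and the cyclised product (possibly relayed by the diisopropylamine in the flask), which would equalise the two sulfur-bearing ring carbons and erode the enantiomeric purity; ring closure through the substituted allyl terminus to a four-membered ring; slow closure of the chlorohydrin alkoxide or a sluggish endo opening of the relay epoxide. Fallback (stepwise, ring closed by olefin metathesis): setting out from 7, 1-lithio-1-methoxypropa-1,2-diene F1 (from methoxyallene and n-BuLi, THF, −40 °C) opens the epoxide CH2 and the alkoxide closes onto CH2Cl to give (2R)-2-(2-methoxybuta-2,3-dien-1-yl)-2-nonadecyloxirane F2. Vinylmagnesium bromide with catalytic CuI then opens the new epoxide at its CH2 to give (4S)-6-methoxy-4-nonadecylocta-1,6,7-trien-4-ol F3. Dilute aqueous oxalic acid in THF hydrolyses the methoxyallene to the vinyl ketone (5S)-5-hydroxy-5-nonadecylocta-1,7-dien-3-one F4. Ring-closing metathesis with the second-generation Grubbs catalyst (H2IMes)(PCy3)Cl2Ru=CHPh in CH2Cl2 closes the C2=C3 bond, and the fallback comes back to the route at 18.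

2. Step 7. What may go wrong: acid- or mercury-promoted dehydration of the tertiary β-hydroxy ketone followed by aromatisation, or retro-aldol ring opening, during the unmasking. Fallback (protecting-group detour): setting out from 17, silylation with Et3SiOTf and 2,6-lutidine in CH2Cl2 gives triethyl{[(1S)-3,5-bis(methylsulfanyl)-1-nonadecylcyclohex-3-en-1-yl]oxy}silane F5. The HgCl2/CaCO3 hydrolysis is run on this ether to give (5S)-5-nonadecyl-5-[(triethylsilyl)oxy]cyclohex-2-en-1-one F6. HF·pyridine in THF at 0 °C removes the silyl group, and the fallback comes back to the route at 18.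

3. Step 3. What may go wrong: opening of the acid-sensitive 2,2-disubstituted epoxide by chloride or adventitious HCl during the deoxychlorination, or a stalled substitution next to the quaternary carbon. Fallback (sulfonate instead of chloride as the relay leaving group): setting out from 6, TsCl, Et3N and catalytic DMAP in CH2Cl2 at 0 °C give [(2R)-2-nonadecyloxiran-2-yl]methyl 4-methylbenzenesulfonate F7, which is used in step 6 in place of 7. The epoxide CH2 should again be attacked first by 12 because the sulfonate sits on a neopentyl-type carbon; the alkoxide then expels tosylate, and the fallback comes back to the route at relay epoxide 14.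

Further compounds
F1 | step 6 | 1-lithio-1-methoxypropa-1,2-diene | COC([Li])=C=C
F2 | step 6 | (2R)-2-(2-methoxybuta-2,3-dien-1-yl)-2-nonadecyloxirane | CCCCCCCCCCCCCCCCCCC[C@@]1(CC(OC)=C=C)CO1
F3 | step 6 | (4S)-6-methoxy-4-nonadecylocta-1,6,7-trien-4-ol | CCCCCCCCCCCCCCCCCCC[C@](O)(CC=C)CC(OC)=C=C
F4 | step 6 | (5S)-5-hydroxy-5-nonadecylocta-1,7-dien-3-one | CCCCCCCCCCCCCCCCCCC[C@](O)(CC=C)CC(=O)C=C
F5 | step 7 | triethyl{[(1S)-3,5-bis(methylsulfanyl)-1-nonadecylcyclohex-3-en-1-yl]oxy}silane | CCCCCCCCCCCCCCCCCCC[C@]1(O[Si](CC)(CC)CC)CC(SC)C=C(SC)C1
F6 | step 7 | (5S)-5-nonadecyl-5-[(triethylsilyl)oxy]cyclohex-2-en-1-one | CCCCCCCCCCCCCCCCCCC[C@]1(O[Si](CC)(CC)CC)CC=CC(=O)C1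
F7 | step 3 | [(2R)-2-nonadecyloxiran-2-yl]methyl 4-methylbenzenesulfonate | CCCCCCCCCCCCCCCCCCC[C@]1(COS(=O)(=O)c2ccc(C)cc2)CO1
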